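The route rests on cutting the O1–C8a bond of ring C. Ring A of the target carries O1, O5 and O7 on C8a, C5 and C7, all ortho or para to C4a and thus conjugated with the C4 carbonyl; a C–F bond at each of these carbons is activated for addition–elimination. A symmetric 2,4,6-trifluoro-3,5-dimethylphenyl ketone therefore stands in for ring A. In the key step the enolate oxygen of 1-(3-benzyloxy-4,5-dimethoxyphenyl)-3-(2,4,6-trifluoro-3,5-dimethylphenyl)propane-1,3-dione displaces one ortho fluoride, closing the pyranone and completing the 6,8-dimethylflavone skeleton. The two remaining fluorides are then exchanged for benzyloxy groups and all benzyl ethers are removed together.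

Key step: step 6

Assumption: 3-hydroxy-4,5-dimethoxybenzoic acid is taken as a purchasable compound; the 1,3-diketone is drawn as its diketo tautomer although the chelated enol should dominate in solution.

Step 1
Reactants: 1 1,3,5-trifluorobenzene; 2 iodomethane
Product: 4 2,4,6-trifluorotoluene, via aryllithium 3 (not isolated)
Conditions: n-BuLi (1.05 equiv), THF, −78 °C, 1 h; MeI (1.2 equiv), −78 °C → rt
Reagents that add atoms: iodomethane 2 (CI)
Why: Every C–H of 1 lies between two fluorines and is therefore acidic enough for ortho-lithiation by n-BuLi at −78 °C, where aryllithium 3 does not yet lose LiF, and 3 is then methylated by iodomethane in an SN2 alkylation.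

Step 2
Reactants: 4 2,4,6-trifluorotoluene; 2 iodomethane
Product: 6 1,3,5-trifluoro-2,4-dimethylbenzene, via aryllithium 5 (not isolated)
Conditions: n-BuLi (1.05 equiv), THF, −78 °C, 1 h; MeI (1.2 equiv), −78 °C → rt
Reagents that add atoms: iodomethane 2 (CI)
Why: The two remaining ring hydrogens of 4 are equivalent and again flanked by two fluorines, so a second ortho-lithiation followed by SN2 methylation can give only one dimethyl isomer, ring metalation between two fluorines being much faster than benzylic deprotonation.

Step 3
Reactants: 6 1,3,5-trifluoro-2,4-dimethylbenzene; 7 N-methoxy-N-methylacetamide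
Product: 9 1-(2,4,6-trifluoro-3,5-dimethylphenyl)ethanone, via aryllithium 8 (not isolated)
Conditions: n-BuLi (1.05 equiv), THF, −78 °C, 1 h; 7 (1.2 equiv), −78 °C, 2 h, then → 0 °C; 1 M HCl
Reagents that add atoms: N-methoxy-N-methylacetamide 7 (CON(C)C(C)=O)
Why: The last ring hydrogen of 6 is removed in the same ortho-lithiation and aryllithium 8 adds to the Weinreb amide to form a chelated tetrahedral adduct that releases the methyl ketone only on acidic work-up (Weinreb ketone synthesis), which rules out double addition.

Step 4
Reactants: 10 3-hydroxy-4,5-dimethoxybenzoic acid; 11 benzyl bromide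
Product: 13 3-benzyloxy-4,5-dimethoxybenzoic acid, via benzyl ester 12 (not isolated)
Conditions: BnBr (2.3 equiv), K2CO3 (3 equiv), DMF, 60 °C; then 2 M NaOH, MeOH, 60 °C; HCl to pH 2
Reagents that add atoms: benzyl bromide 11 (BrCc1ccccc1)
Why: A Williamson etherification benzylates the phenoxide while the carboxylate is esterified alongside, and saponification of benzyl ester 12 in the same flask frees the acid without touching the aryl benzyl ether.

Step 5
Reactants: 9 1-(2,4,6-trifluoro-3,5-dimethylphenyl)ethanone; 13 3-benzyloxy-4,5-dimethoxybenzoic acid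
Product: 16 1-(3-benzyloxy-4,5-dimethoxyphenyl)-3-(2,4,6-trifluoro-3,5-dimethylphenyl)propane-1,3-dione, via acid chloride 14 (not isolated), via lithium enolate 15 (not isolated)
Conditions: 13, (COCl)2 (1.3 equiv), DMF (cat.), CH2Cl2, 0 °C → rt, evaporate; 9, LiN(SiMe3)2 (2.2 equiv), THF, −78 °C, then crude 14 in THF, −78 → 0 °C; 1 M HCl
Reagents that add atoms: none
Why: The acid is activated as acid chloride 14 and C-acylates lithium enolate 15 in a crossed Claisen-type acylation, the second equivalent of LiN(SiMe3)2 converting the more acidic diketone into its lithium chelate as it forms, which protects it from a second acylation and, at or below 0 °C, should not yet displace fluoride.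

Step 6
Reactants: 16 1-(3-benzyloxy-4,5-dimethoxyphenyl)-3-(2,4,6-trifluoro-3,5-dimethylphenyl)propane-1,3-dione
Product: 18 2-(3-benzyloxy-4,5-dimethoxyphenyl)-5,7-difluoro-6,8-dimethylchromen-4-one, via cesium diketonate 17 (not isolated)
Conditions: Cs2CO3 (1.5 equiv), MeCN (0.05 M), 60 °C
Reagents that add atoms: none
Why: Cs2CO3 converts 16 into diketonate 17, whose oxygen on the carbon bearing ring B adds to the ortho C–F carbon (future C8a) to give a Meisenheimer intermediate with its charge on C4a, C6 and C8, stabilised by the C4 carbonyl and inductively by the fluorines at C5 and C7 that sit meta to the site of attack; loss of fluoride restores aromaticity and forms O1–C8a. The closest known reaction type is the intramolecular SNAr O-arylation of 1-(2-fluoroaryl)-1,3-diketone enolates, an established entry to chromones and flavones. Ring C closes as a six-membered ring by addition–elimination at an sp2 carbon, formally a 6-endo-trig attack with respect to the C4a=C8a bond that relays the charge to the carbonyl. No stereocentre is formed. The step needs O- and not C-arylation and a single regiochemistry: carbon attack would have to build a four-membered ring, the two ortho fluorides are interchangeable through the mirror plane of the 2,4,6-trifluoro-3,5-dimethylphenyl group, and the para fluoride cannot be reached within the molecule. Moderate dilution in MeCN, a solvent that cannot release a competing amine nucleophile, should hold back intermolecular displacement of the still activated C5 and C7 fluorides.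

Step 7
Reactants: 18 2-(3-benzyloxy-4,5-dimethoxyphenyl)-5,7-difluoro-6,8-dimethylchromen-4-one; 19 benzyl alcohol
Product: 21 5,7-bis(benzyloxy)-2-(3-benzyloxy-4,5-dimethoxyphenyl)-6,8-dimethylchromen-4-one, via 7-benzyloxy-5-fluoro flavone 20 (not isolated)
Conditions: BnOH (6 equiv), NaH (5 equiv), THF, 0 °C → rt; then 18, DMSO, 60 → 90 °C
Reagents that add atoms: benzyl alcohol 19 (OCc1ccccc1)
Why: This is a twofold SNAr in which benzyloxide adds to C7 and then C5, para and ortho to C4a and hence to the C4 carbonyl that stabilises each Meisenheimer intermediate, and expels fluoride; the oxygen substituents already on ring A sit meta to the carbon under attack and so should not shut down the second exchange.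

Step 8
Reactants: 21 5,7-bis(benzyloxy)-2-(3-benzyloxy-4,5-dimethoxyphenyl)-6,8-dimethylchromen-4-one
Product: 22 5,7-dihydroxy-2-(3-hydroxy-4,5-dimethoxyphenyl)-6,8-dimethylchromen-4-one (the target; no stereocentres)
Conditions: H2 (1 atm), 10% Pd/C, THF/MeOH 1:1, rt
Reagents that add atoms: none
Why: Hydrogenolysis over palladium on carbon cleaves the three benzyl aryl ethers to toluene and the free phenols, while the methyl ethers and the conjugated C2=C3 bond of the flavone are expected to survive hydrogen at atmospheric pressure.

Compound list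
1 | 1,3,5-trifluorobenzene | Fc1cc(F)cc(F)c1 | starting material
2 | iodomethane | CI | starting material
3 | (2,4,6-trifluorophenyl)lithium | [Li]c1c(F)cc(F)cc1F | intermediate
4 | 2,4,6-trifluorotoluene (1,3,5-trifluoro-2-methylbenzene) | Cc1c(F)cc(F)cc1F | intermediate
5 | (2,4,6-trifluoro-3-methylphenyl)lithium | [Li]c1c(F)cc(F)c(C)c1F | intermediate
6 | 1,3,5-trifluoro-2,4-dimethylbenzene | Cc1c(F)cc(F)c(C)c1F | intermediate
7 | N-methoxy-N-methylacetamide | CON(C)C(C)=O | starting material
8 | (2,4,6-trifluoro-3,5-dimethylphenyl)lithium | [Li]c1c(F)c(C)c(F)c(C)c1F | intermediate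
9 | 1-(2,4,6-trifluoro-3,5-dimethylphenyl)ethanone | CC(=O)c1c(F)c(C)c(F)c(C)c1F | intermediate
10 | 3-hydroxy-4,5-dimethoxybenzoic acid | COc1cc(C(=O)O)cc(O)c1OC | starting material
11 | benzyl bromide | BrCc1ccccc1 | starting material
12 | benzyl 3-benzyloxy-4,5-dimethoxybenzoate | COc1cc(C(=O)OCc2ccccc2)cc(OCc2ccccc2)c1OC | intermediate
13 | 3-benzyloxy-4,5-dimethoxybenzoic acid | COc1cc(C(=O)O)cc(OCc2ccccc2)c1OC | intermediate
14 | 3-benzyloxy-4,5-dimethoxybenzoyl chloride | COc1cc(C(Cl)=O)cc(OCc2ccccc2)c1OC | intermediate
15 | lithium 1-(2,4,6-trifluoro-3,5-dimethylphenyl)ethenolate | [Li+].[O-]C(=C)c1c(F)c(C)c(F)c(C)c1F | intermediate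
16 | 1-(3-benzyloxy-4,5-dimethoxyphenyl)-3-(2,4,6-trifluoro-3,5-dimethylphenyl)propane-1,3-dione | COc1cc(C(=O)CC(=O)c2c(F)c(C)c(F)c(C)c2F)cc(OCc2ccccc2)c1OC | intermediate
17 | cesium (Z)-1-(3-benzyloxy-4,5-dimethoxyphenyl)-3-oxo-3-(2,4,6-trifluoro-3,5-dimethylphenyl)prop-1-en-1-olate | [Cs+].[O-]/C(=C\C(=O)c1c(F)c(C)c(F)c(C)c1F)c1cc(OC)c(OC)c(OCc2ccccc2)c1 | intermediate
18 | 2-(3-benzyloxy-4,5-dimethoxyphenyl)-5,7-difluoro-6,8-dimethylchromen-4-one | COc1cc(-c2cc(=O)c3c(F)c(C)c(F)c(C)c3o2)cc(OCc2ccccc2)c1OC | intermediate
19 | benzyl alcohol | OCc1ccccc1 | starting material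
20 | 7-benzyloxy-2-(3-benzyloxy-4,5-dimethoxyphenyl)-5-fluoro-6,8-dimethylchromen-4-one | COc1cc(-c2cc(=O)c3c(F)c(C)c(OCc4ccccc4)c(C)c3o2)cc(OCc2ccccc2)c1OC | intermediate
21 | 5,7-bis(benzyloxy)-2-(3-benzyloxy-4,5-dimethoxyphenyl)-6,8-dimethylchromen-4-one | COc1cc(-c2cc(=O)c3c(OCc4ccccc4)c(C)c(OCc4ccccc4)c(C)c3o2)cc(OCc2ccccc2)c1OC | intermediate
22 | 5,7-dihydroxy-2-(3-hydroxy-4,5-dimethoxyphenyl)-6,8-dimethylchromen-4-one (5,7,3'-trihydroxy-4',5'-dimethoxy-6,8-dimethylflavone) | COc1cc(-c2cc(=O)c3c(O)c(C)c(O)c(C)c3o2)cc(O)c1OC | target

Total step count: 8. Longest linear sequence: 7 steps (steps 1, 2, 3, 5, 6, 7 and 8; step 4 supplies the ring B acid).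

Steps most likely to fail

Step 7. After the exchange at C7, the second displacement at C5, an ipso carbon wedged between the C6 methyl group and the peri carbonyl, may stall. Prolonged heating with excess alkoxide may then lead to attack at C2 and opening of the pyranone. The fallback splits the exchange and brings in the second oxygen with an α-effect nucleophile that reacts under milder, weakly basic conditions and delivers the phenol itself. It sets out from 18: sodium benzyloxide (1.1 equiv, THF, 0 °C → rt) should stop at 20, which is now isolated. (E)-Benzaldehyde oxime and Cs2CO3 in DMSO at 70 °C should then displace the C5 fluoride to give (E)-benzaldehyde O-[7-benzyloxy-2-(3-benzyloxy-4,5-dimethoxyphenyl)-6,8-dimethyl-4-oxochromen-5-yl]oxime F1. Under the same conditions this should eliminate benzonitrile to give 7-benzyloxy-2-(3-benzyloxy-4,5-dimethoxyphenyl)-5-hydroxy-6,8-dimethylchromen-4-one F2. Hydrogenolysis of F2 under the conditions of step 8 removes the two remaining benzyl groups and comes back to the route at 22.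

Step 5. The hindered lithium enolate 15 may be acylated on oxygen or twice on carbon, so that enol ester and triketone erode the supply of the diketone. The fallback forms the C–C bond by an aldol addition, which cannot over-react, and adjusts the oxidation level afterwards. Purchased 3-hydroxy-4,5-dimethoxybenzaldehyde (COc1cc(C=O)cc(O)c1OC) would be benzylated with 11 (K2CO3, DMF, 60 °C) to 3-benzyloxy-4,5-dimethoxybenzaldehyde F3. Setting out from 9, enolate 15 (LiN(SiMe3)2, THF, −78 °C) should add to F3 to give racemic 3-(3-benzyloxy-4,5-dimethoxyphenyl)-3-hydroxy-1-(2,4,6-trifluoro-3,5-dimethylphenyl)propan-1-one F4. Oxidation of this β-hydroxy ketone with Dess–Martin periodinane (CH2Cl2, rt) returns to the route at 16.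

Step 3. Aryllithium 8 may act as a base toward the acetamide, or lose LiF on warming before it has added, so that 6 is recovered or aryne-derived material forms. The fallback sets out from 6 and traps 8 at −78 °C with acetaldehyde, a far more reactive and less hindered electrophile, to give racemic 1-(2,4,6-trifluoro-3,5-dimethylphenyl)ethanol F5. Oxidation of this benzylic alcohol with Dess–Martin periodinane (CH2Cl2, rt) comes back to the route at 9.

The key step (step 6) is not ranked among these three because its reaction type is established for this substrate class and its ring closure is intramolecular.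

Further compounds
F1 | step 7 | (E)-benzaldehyde O-[7-benzyloxy-2-(3-benzyloxy-4,5-dimethoxyphenyl)-6,8-dimethyl-4-oxochromen-5-yl]oxime | COc1cc(-c2cc(=O)c3c(O/N=C/c4ccccc4)c(C)c(OCc4ccccc4)c(C)c3o2)cc(OCc2ccccc2)c1OC
F2 | step 7 | 7-benzyloxy-2-(3-benzyloxy-4,5-dimethoxyphenyl)-5-hydroxy-6,8-dimethylchromen-4-one | COc1cc(-c2cc(=O)c3c(O)c(C)c(OCc4ccccc4)c(C)c3o2)cc(OCc2ccccc2)c1OC
F3 | step 5 | 3-benzyloxy-4,5-dimethoxybenzaldehyde | COc1cc(C=O)cc(OCc2ccccc2)c1OC
F4 | step 5 | rac-3-(3-benzyloxy-4,5-dimethoxyphenyl)-3-hydroxy-1-(2,4,6-trifluoro-3,5-dimethylphenyl)propan-1-one | COc1cc(C(O)CC(=O)c2c(F)c(C)c(F)c(C)c2F)cc(OCc2ccccc2)c1OC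
F5 | step 3 | rac-1-(2,4,6-trifluoro-3,5-dimethylphenyl)ethanol | CC(O)c1c(F)c(C)c(F)c(C)c1F
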